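## Retrosynthetic overview
1. Target ⇒ one hydrogenation that saturates the side-chain alkene and removes an O-benzyl group ⇒ 5-[(E)-octenyl] N-methoxy-4-pyridone benzyl ether.
2. Ring B (pyridone) ⇒ two C–N bonds. MeONH2 bridges the C2 and C8a carbonyls of a 1,3,5-trione, as the nitrogen does in the biogenesis.
3. Ring A (carbocycle) ⇒ the C4a–C5 bond inside an unbranched C18 chain. The C4a methylene attacks a π-allylpalladium formed by enantioselective Pd–H addition to the chain diene, and this sets C5.
4. C18 dienyl trione ⇒ C16 β-diketone + C2 glycolyl unit (dianion acylation) ⇒ C14 methyl ketone + methoxyacetate (Claisen) ⇒ C13 dienoic acid + MeLi ⇒ Wittig reaction of (E)-oct-2-enal with a C5 ylide.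
5. Ring order: A first, then B, both in one flask from the open chain.

Assumption: the alkaloid is taken to arise like its congener antidesmone, from an unbranched C16 acetate chain joined at its carboxyl carbon (C3) to a C2 amino acid unit (C2, CH2OH, N); ring A closes by C4a–C5 bond formation within this C18 chain, ring B closes by nitrogen condensing with chain carbonyls, and the two O-methyl groups are decorations that are brought in here with the building blocks.

Labels: C2–C8a follow the quinolinone numbering of the target, and C1′–C8′ are the side-chain carbons.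

## Route

Step 1
Reactants: 1 (4-carboxybutyl)triphenylphosphonium bromide; 2 (E)-oct-2-enal
Product: 4 (5Z,7E)-trideca-5,7-dienoic acid, via phosphorus ylide 3 (not isolated)
Conditions: KOtBu (2.1 equiv), THF, 0 °C; then 2, −78 → 23 °C; 1 M HCl work-up
Reagents that add atoms: none
Why: Wittig olefination in which the non-stabilised carboxylate ylide adds to the enal under kinetic control, making the new C5=C1′ bond mainly Z and leaving the E-alkene of 2 untouched; the Z/E ratio is not critical because step 5 erases the diene geometry.

Step 2
Reactants: 4 (5Z,7E)-trideca-5,7-dienoic acid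
Product: 5 (6Z,8E)-tetradeca-6,8-dien-2-one
Conditions: MeLi (2.2 equiv), Et2O, 0 °C; inverse quench into cold 1 M HCl
Reagents that add atoms: methyllithium, [Li]C
Why: Organolithium addition to a lithium carboxylate gives a geminal dilithium diolate that collapses to the methyl ketone only on quench, so over-addition is avoided and the isolated diene is inert to MeLi.

Step 3
Reactants: 5 (6Z,8E)-tetradeca-6,8-dien-2-one; 6 methyl 2-methoxyacetate
Product: 7 (8Z,10E)-1-methoxyhexadeca-8,10-diene-2,4-dione
Conditions: KOtBu (2.0 equiv), 6 (2.0 equiv), THF, 0 → 23 °C (5 added slowly); 1 M HCl work-up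
Reagents that add atoms: methyl 2-methoxyacetate 6, COCC(=O)OC
Why: Crossed Claisen condensation under equilibrating conditions acylates the methyl group (the future C4a), because the unsubstituted diketonate is the thermodynamic sink and the α-alkoxy ester is an activated acyl donor; this completes the linear C16 chain.

Step 4
Reactants: 7 (8Z,10E)-1-methoxyhexadeca-8,10-diene-2,4-dione; 8 2-(benzyloxy)-N-methoxy-N-methylacetamide
Product: 10 (10Z,12E)-1-(benzyloxy)-3-methoxyoctadeca-10,12-diene-2,4,6-trione, via dilithio dianion 9 (not isolated)
Conditions: LiN(iPr)2 (LDA, 2.1 equiv), THF, −78 → 0 °C, 45 min; then 8 (1.05 equiv), −78 → −20 °C; cold 1 M HCl quench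
Reagents that add atoms: 2-(benzyloxy)-N-methoxy-N-methylacetamide 8, CON(C)C(=O)COCc1ccccc1
Why: β-Diketone dianion γ-acylation (Hauser–Harris type) combined with a Weinreb ketone synthesis, in which the second deprotonation goes to the CH2OMe group (C3), which is about two pK units more acidic than the α-alkyl CH2 (C8) and is lithium-chelated, while the stable tetrahedral chelate prevents proton quench by the product and over-acylation.

Step 5
Reactants: 10 (10Z,12E)-1-(benzyloxy)-3-methoxyoctadeca-10,12-diene-2,4,6-trione; 11 O-methylhydroxylamine hydrochloride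
Product: 13 (5S)-2-[(benzyloxy)methyl]-1,3-dimethoxy-5-[(E)-oct-1-en-1-yl]-5,6,7,8-tetrahydroquinolin-4(1H)-one, via cyclised trione 12 (not isolated)
Conditions: [Pd(η3-C3H5)Cl]2 (2.5 mol %), (S)-(CF3)3-tBu-PHOX = (S)-2-{2-[bis(4-(trifluoromethyl)phenyl)phosphanyl]-5-(trifluoromethyl)phenyl}-4-tert-butyl-4,5-dihydrooxazole (6 mol %), NaB[3,5-(CF3)2C6H3]4 (6 mol %), Et3N (20 mol %), [Et3NH][B(3,5-(CF3)2C6H3)4] (10 mol %), CH2Cl2 (0.02 M), 23 °C; then evaporate, 11 (1.3 equiv), NaOAc (1.3 equiv), EtOH, 23 → 78 °C
Reagents that add atoms: O-methylhydroxylamine hydrochloride 11, CON.Cl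
Why: Proposed new method: zerovalent palladium released from the allyl precatalyst is protonated by Et3NH+ to a cationic Pd–H that adds reversibly to the diene (H to C3′), and the resulting 1,3-dialkyl π-allyl complex of divalent palladium equilibrates by π-σ-π and reversible β-hydride elimination, so the Z,E geometry of 10 is irrelevant; the C4a enolate carbon attacks it anti at C5, where the six-membered closure outruns the seven-, eight- and nine-membered alternatives and O-allylation is reversible, while the chiral P,N ligand selects the allyl face and sets the only stereocentre (S here, the spatial arrangement of the target) and leaves an E C1′=C2′ alkene; the closest known reaction types are the intermolecular Pd–PHOX/ammonium co-catalysed enantioselective hydroalkylation of internal 1,3-dienes with β-diketones and the racemic intramolecular Pd-catalysed addition of active methylene compounds to dienes; the second stage is the classical cyclocondensation of a 1,3,5-triketone with an amine to a 4-pyridone, in which MeONH2 bridges C2 and C8a with loss of two waters and C3 and C4a become sp2, so their configurations do not matter.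

Step 6
Reactants: 13 (5S)-2-[(benzyloxy)methyl]-1,3-dimethoxy-5-[(E)-oct-1-en-1-yl]-5,6,7,8-tetrahydroquinolin-4(1H)-one
Product: 14 (5R)-2-(hydroxymethyl)-1,3-dimethoxy-5-octyl-5,6,7,8-tetrahydroquinolin-4(1H)-one
Conditions: H2 (1 atm), 10 % Pd/C, EtOAc–EtOH, 23 °C, vigorous stirring, stopped after uptake of 2 equiv
Reagents that add atoms: none
Why: Heterogeneous catalytic hydrogenation saturates the 1,2-disubstituted alkene and hydrogenolyses the benzyl ether in one operation, while the vinylogous-amide ring, the N–OMe bond and the heterobenzylic C–O bond are inert at 1 atm in neutral solvent; no bond at C5 is touched, and the descriptor changes from S to R only because octyl now ranks below C6.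

## Compound list
1 | (4-carboxybutyl)triphenylphosphonium bromide | [Br-].OC(=O)CCCC[P+](c1ccccc1)(c1ccccc1)c1ccccc1 | starting material
2 | (E)-oct-2-enal | CCCCC/C=C/C=O | starting material
3 | potassium 5-(triphenyl-λ5-phosphanylidene)pentanoate (ylide, not isolated) | [K+].[O-]C(=O)CCCC=P(c1ccccc1)(c1ccccc1)c1ccccc1 | intermediate
4 | (5Z,7E)-trideca-5,7-dienoic acid | CCCCC/C=C/C=C\CCCC(=O)O | intermediate
5 | (6Z,8E)-tetradeca-6,8-dien-2-one | CCCCC/C=C/C=C\CCCC(C)=O | intermediate
6 | methyl 2-methoxyacetate | COCC(=O)OC | starting material
7 | (8Z,10E)-1-methoxyhexadeca-8,10-diene-2,4-dione (largely enolised) | CCCCC/C=C/C=C\CCCC(=O)CC(=O)COC | intermediate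
8 | 2-(benzyloxy)-N-methoxy-N-methylacetamide | CON(C)C(=O)COCc1ccccc1 | starting material
9 | dilithium dianion of 7, deprotonated at the central CH2 and at CH2OMe (not isolated) | [Li+].[Li+].CCCCC/C=C/C=C\CCCC(=O)[CH-]C(=O)[CH-]OC | intermediate
10 | (10Z,12E)-1-(benzyloxy)-3-methoxyoctadeca-10,12-diene-2,4,6-trione (the methoxy-bearing carbon is configurationally labile and unspecified) | CCCCC/C=C/C=C\CCCC(=O)CC(=O)C(OC)C(=O)COCc1ccccc1 | intermediate
11 | O-methylhydroxylamine hydrochloride | CON.Cl | starting material
12 | 4-(benzyloxy)-1-{(6S)-2-hydroxy-6-[(E)-oct-1-en-1-yl]cyclohex-1-en-1-yl}-2-methoxybutane-1,3-dione (drawn as the ring enol, methoxy-bearing carbon labile, not isolated) | CCCCCC/C=C/[C@@H]1CCCC(O)=C1C(=O)C(OC)C(=O)COCc2ccccc2 | intermediate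
13 | (5S)-2-[(benzyloxy)methyl]-1,3-dimethoxy-5-[(E)-oct-1-en-1-yl]-5,6,7,8-tetrahydroquinolin-4(1H)-one | CCCCCC/C=C/[C@@H]1CCCc2c1c(=O)c(OC)c(COCc3ccccc3)n2OC | intermediate
14 | (5R)-2-(hydroxymethyl)-1,3-dimethoxy-5-octyl-5,6,7,8-tetrahydroquinolin-4(1H)-one | CCCCCCCC[C@@H]1CCCc2c1c(=O)c(OC)c(CO)n2OC | target

## Counts and risks
Total steps: 6. Longest linear sequence: 6 (from 1 and 2 to 14).

**Step 5 (highest risk).**
- No intramolecular enantioselective case of this hydroalkylation is known.
- The trione may bind palladium as a chelate, and internal dialkyl dienes insert slowly.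
- The ee is unproven. The sense of induction of the (S)-ligand must be confirmed by comparing the optical rotation of 14 with that of the natural product. If it is wrong, the (R)-ligand is used.
- Chloride and the alkoxyamine added in the second stage should deactivate the cationic palladium hydride before heating, but this also needs checking.
- MeONH2 may stop at an oxime ether, or the trione may close to the 4-pyranone.

The fallback sets out from 7 and comes back at 12. The one-flask double closure on the C18 chain is given up, and ring A is closed one stage earlier, on the C16 β-diketone. This is the pronucleophile class for which the intermolecular reaction is established. Compound 7 alone is cyclised under the Pd–H catalysis to 1-{(6S)-2-hydroxy-6-[(E)-oct-1-en-1-yl]cyclohex-1-en-1-yl}-2-methoxyethan-1-one F1, whose ee can be measured and optimised on a simple compound. The C2 unit is attached afterwards by treating F1 with LiN(iPr)2 (2 equiv) and then 8. This gives 12, which is now isolated. A separate condensation of 12 with 11 leads to 13.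

**Step 4.** The second deprotonation could occur partly at C8 instead of C3. The dianion could also simply deprotonate 8, and the trione could cyclise on work-up.

The fallback sets out from 7 and comes back at 14. It costs one extra step. The C2 unit is brought in at the carboxyl oxidation level under equilibrating alkoxide conditions instead of by kinetic dianion chemistry.
- Compound 7 with dimethyl oxalate and NaOMe in MeOH–THF undergoes Claisen acylation at the CH2OMe group. This gives methyl (10Z,12E)-3-methoxy-2,4,6-trioxooctadeca-10,12-dienoate F2.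
- The conditions of step 5 take F2 through methyl 4-{(6S)-2-hydroxy-6-[(E)-oct-1-en-1-yl]cyclohex-1-en-1-yl}-3-methoxy-2,4-dioxobutanoate F3 (not isolated). The isolated product is methyl (5S)-1,3-dimethoxy-5-[(E)-oct-1-en-1-yl]-4-oxo-1,4,5,6,7,8-hexahydroquinoline-2-carboxylate F4.
- NaBH4/CaCl2 in MeOH reduces the activated ester of F4. This gives (5S)-2-(hydroxymethyl)-1,3-dimethoxy-5-[(E)-oct-1-en-1-yl]-5,6,7,8-tetrahydroquinolin-4(1H)-one F5.
- Saturation of the alkene of F5 (H2, Pd/C) gives 14.

**Step 6.** Pd/C can move the C1′=C2′ double bond to C5=C1′ before saturation, which would erode the ee. Over-reduction of the N–O bond or the heterobenzylic C–O bond is also possible.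

The fallback sets out from 13 and comes back at 14. The alkene is first reduced without any metal, using diimide generated from 2-nitrobenzenesulfonohydrazide and Et3N in MeCN at 23 °C. This concerted syn transfer has no allyl intermediates and gives (5R)-2-[(benzyloxy)methyl]-1,3-dimethoxy-5-octyl-5,6,7,8-tetrahydroquinolin-4(1H)-one F6. Only then is the benzyl group removed by brief hydrogenolysis over Pd(OH)2/C, when no alkene is left to migrate.

## Further compounds
F1 | step 5 | 1-{(6S)-2-hydroxy-6-[(E)-oct-1-en-1-yl]cyclohex-1-en-1-yl}-2-methoxyethan-1-one | CCCCCC/C=C/[C@@H]1CCCC(O)=C1C(=O)COC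
F2 | step 4 | methyl (10Z,12E)-3-methoxy-2,4,6-trioxooctadeca-10,12-dienoate | CCCCC/C=C/C=C\CCCC(=O)CC(=O)C(OC)C(=O)C(=O)OC
F3 | step 4 | methyl 4-{(6S)-2-hydroxy-6-[(E)-oct-1-en-1-yl]cyclohex-1-en-1-yl}-3-methoxy-2,4-dioxobutanoate | CCCCCC/C=C/[C@@H]1CCCC(O)=C1C(=O)C(OC)C(=O)C(=O)OC
F4 | step 4 | methyl (5S)-1,3-dimethoxy-5-[(E)-oct-1-en-1-yl]-4-oxo-1,4,5,6,7,8-hexahydroquinoline-2-carboxylate | CCCCCC/C=C/[C@@H]1CCCc2c1c(=O)c(OC)c(C(=O)OC)n2OC
F5 | step 4 | (5S)-2-(hydroxymethyl)-1,3-dimethoxy-5-[(E)-oct-1-en-1-yl]-5,6,7,8-tetrahydroquinolin-4(1H)-one | CCCCCC/C=C/[C@@H]1CCCc2c1c(=O)c(OC)c(CO)n2OC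
F6 | step 6 | (5R)-2-[(benzyloxy)methyl]-1,3-dimethoxy-5-octyl-5,6,7,8-tetrahydroquinolin-4(1H)-one | CCCCCCCC[C@@H]1CCCc2c1c(=O)c(OC)c(COCc3ccccc3)n2OC
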